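**Retrosynthetic overview**
- The plan rests on ring B (C1 CO2Me, C2 OH, C3 Me, C4 OH, C5 O-aroyl, C6 Me). The chain Me–C3–C4(O)–C5(O)–C6–Me is hexane-3,4-dione, and C1, C2 and the ester carbon are dimethyl malonate.
- The last operations free ring A (acetal hydrolysis, debenzylation). Before them, a 5-aroyloxycyclohexane-1,3-dione is aromatised by oxidation, so O2 and O4 appear as free phenols and only O5 is acylated.
- The key disconnection cuts C1–C6 (Michael) and C2–C3 (Dieckmann). It leads back to dimethyl malonate and the mono-enol aroate of hexane-3,4-dione, so the depside C5–O–CO bond is made earlier as an enol O-acylation.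
- The aroyl unit is protected haematommic acid, made from methyl orsellinate by C3' formylation, benzylation, acetalisation, saponification and conversion to the acyl fluoride.
- Ring A is purchased. Ring B is the only ring built; it is closed in the key step and aromatised directly afterwards.

Key step: step 8

Remark on stereochemistry: the target has no stereocentre, stereogenic axis or stereogenic double bond. It is achiral, so no enantiocontrol is needed and the sp3 centres formed on the way are erased.
Remark on numbering: ring B atoms are C1–C6 as above. Ring A atoms are primed (C1' carboxyl, C2' O, C3' CHO, C4' O, C5' H, C6' Me).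

**Step 1**
Reactants: 1 methyl orsellinate
Product: 2 methyl 3-formyl-2,4-dihydroxy-6-methylbenzoate (methyl haematommate)
Conditions: Cl2CHOMe, TiCl4, CH2Cl2, −10 → 0 °C; then 1 M HCl
Reagents that add atoms: dichloromethyl methyl ether, COC(Cl)Cl; water, O
Why: Rieche formylation, in which the titanium(IV) phenoxide of 1 should deliver the chloro(methoxy)methyl cation to C3', the carbon ortho to both oxygens, and any C5' isomer is removed by chromatography.

**Step 2**
Reactants: 2 methyl haematommate
Product: 3 methyl 2,4-bis(benzyloxy)-3-formyl-6-methylbenzoate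
Conditions: BnBr, K2CO3, DMF, 70 °C
Reagents that add atoms: benzyl bromide, BrCc1ccccc1
Why: Williamson ether synthesis, in which warm DMF and excess carbonate overcome the hydrogen bonding of both chelated phenols while the non-enolisable aldehyde and the methyl ester stay inert.

**Step 3**
Reactants: 3 dibenzyl aldehyde ester; 4 ethylene glycol
Product: 5 methyl 2,4-bis(benzyloxy)-3-(1,3-dioxolan-2-yl)-6-methylbenzoate
Conditions: PPTS (cat.), toluene, Dean–Stark, reflux
Reagents that add atoms: none
Why: Acid-catalysed acetalisation with azeotropic removal of water masks the aldehyde, which would otherwise undergo Knoevenagel condensation with malonate in step 8.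

**Step 4**
Reactants: 5 acetal methyl ester
Product: 6 2,4-bis(benzyloxy)-3-(1,3-dioxolan-2-yl)-6-methylbenzoic acid
Conditions: KOH, DMSO/H2O, 90 °C; then 1 M HCl, 0 °C, to pH 4
Reagents that add atoms: potassium hydroxide, [K+].[OH-]
Why: Saponification of a di-ortho-substituted benzoate needs poorly solvated hydroxide in hot aqueous DMSO, which benzyl ethers and the acetal tolerate, and the short cold acidification to pH 4 should spare the acetal.

**Step 5**
Reactants: 6 protected haematommic acid
Product: 7 2,4-bis(benzyloxy)-3-(1,3-dioxolan-2-yl)-6-methylbenzoyl fluoride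
Conditions: cyanuric fluoride, pyridine, CH2Cl2, −10 °C → rt
Reagents that add atoms: cyanuric fluoride, Fc1nc(F)nc(F)n1
Why: Exchange of carboxylic acid to acyl fluoride with cyanuric fluoride runs in a pyridine-buffered medium that cannot open the acetal, and it gives the smallest possible acyl halide for a shielded carbonyl.

**Step 6**
Reactants: 8 hexane-3,4-dione
Product: 9 (Z)-4-(trimethylsilyloxy)hex-4-en-3-one
Conditions: TMSCl (1.0 equiv), Et3N, DMF, 50 °C
Reagents that add atoms: chlorotrimethylsilane, C[Si](C)(C)Cl
Why: Silyl enol ether formation under equilibrating amine conditions can give only one mono-enol ether because 8 is symmetrical, the Z isomer is favoured because its C-methyl lies trans to the propanoyl group, and one equivalent of TMSCl limits double silylation.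

**Step 7**
Reactants: 7 acyl fluoride; 9 silyl enol ether
Product: 10 (Z)-4-oxohex-2-en-3-yl 2,4-bis(benzyloxy)-3-(1,3-dioxolan-2-yl)-6-methylbenzoate
Conditions: TBAT (5 mol %), THF, −20 °C → rt
Reagents that add atoms: none
Why: In this fluoride-catalysed O-acylation of a silyl enol ether with an acyl fluoride, the ammonium enolate is released only in catalytic amount, which suppresses aldol self-condensation of the diketone, it reacts at oxygen with the hard acyl fluoride, and the expelled fluoride carries the chain through Si–F bond formation.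

**Step 8**
Reactants: 10 enol aroate of hexane-3,4-dione; 11 dimethyl malonate
Product: 13 methyl 5-{[2,4-bis(benzyloxy)-3-(1,3-dioxolan-2-yl)-6-methylbenzoyl]oxy}-3,6-dimethyl-2,4-dioxocyclohexane-1-carboxylate (mixture of diastereomers/enol tautomers), via Michael adduct 12 (not isolated)
Conditions: 11 (1.2 equiv), NaH (1.1 equiv), THF, 0 °C; then 10, 0 °C → rt; then 60 °C; 1 M HCl, 0 °C, to pH 4
Reagents that add atoms: none
Why: Proposed new method: sodiomalonate adds to the methyl-bearing β-carbon of the 2-aroyloxy enone (C1–C6 bond), proton exchange gives the malonate anion of 12, and on warming the small equilibrium share of ethyl-ketone enolate attacks one malonate ester (C2–C3 bond) and expels methoxide, which is consumed at once in deprotonating the new β-dicarbonyl unit, so the reversible manifold drains into the stabilised anion of 13. The closest known reaction type is the Michael–Dieckmann annulation of dialkyl malonates with hex-4-en-3-one and related enones to dihydro-β-resorcylates, and what has not been shown is this cascade on an enone bearing an acyloxy group on its α-carbon. Ring B closes in the 6-(enolendo)-exo-trig mode, a favoured mode for enolate closures. The four new sp3 centres (C1, C3, C5, C6) are left uncontrolled, because C1, C3 and C5 epimerise through enols and all four become sp2 in step 9. The step needs conjugate addition to beat acyl transfer (to the malonate carbon, to methoxide, or from O5 to O4 in the transient C4–C5 enolate) and 3-exo-tet displacement of the aroate by the malonate anion; the ortho benzyloxy and ortho methyl groups block the approach to the aroyl carbonyl as in a mesitoate, an aroate is a poor leaving group for cyclopropane closure, and preformed sodiomalonate in THF keeps free alkoxide at trace level. The intramolecular acyl-shift isomers lack a comparably acidic proton and stay in equilibrium with 12, so they can drain back towards 13.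

**Step 9**
Reactants: 13 5-aroyloxy cyclohexane-1,3-dione
Product: 15 methyl 5-{[2,4-bis(benzyloxy)-3-(1,3-dioxolan-2-yl)-6-methylbenzoyl]oxy}-2,4-dihydroxy-3,6-dimethylbenzoate, via 3-chloro dione 14 (not isolated)
Conditions: NCS (1.0 equiv), DMF, 0 °C; then Li2CO3, 70 °C, under N2
Reagents that add atoms: N-chlorosuccinimide, O=C1CCC(=O)N1Cl (its chlorine is held only in 14; 15 keeps no reagent atom)
Why: In this N-haloimide halogenation–dehydrohalogenation of a dihydroresorcylate, the enolic C3 between the two carbonyls should take up Cl+ far faster than C5'–H of ring A, the C1=C2 enol of 14 then loses HCl in a vinylogous 1,4-sense (C6–H, C3–Cl) to a dienone that tautomerises to the arene (a C1-chloro isomer would converge by 1,2-loss of HCl), carbonate keeps the medium acid-free, ionisation of the C5–aroate bond is disfavoured because O2 and O4 would sit on nodal carbons of the resulting cation, and the aroyl group has no incentive to move to O4 because O4 belongs to the more acidic phenol (para to CO2Me).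

**Step 10**
Reactants: 15 protected depside acetal
Product: 16 methyl 5-{[2,4-bis(benzyloxy)-3-formyl-6-methylbenzoyl]oxy}-2,4-dihydroxy-3,6-dimethylbenzoate
Conditions: PPTS, acetone/H2O, 40 °C
Reagents that add atoms: water, O
Why: In this acid-catalysed acetal hydrolysis the oxocarbenium ion is stabilised by two ortho alkoxy groups, so very mild acid should suffice and the shielded depside ester and the methyl ester remain untouched.

**Step 11**
Reactants: 16 dibenzyl depside aldehyde
Product: 17 methyl 5-[(3-formyl-2,4-dihydroxy-6-methylbenzoyl)oxy]-2,4-dihydroxy-3,6-dimethylbenzoate (target, CNP0235245.0)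
Conditions: H2 (1 atm), 10% Pd/C, EtOAc, rt, stopped after 2 equiv H2
Reagents that add atoms: none
Why: Catalytic hydrogenolysis of aryl benzyl ethers in a neutral aprotic solvent is expected to outrun reduction of the formyl group, which becomes doubly hydrogen-bonded and deactivated as soon as the flanking phenols are freed.

**Compound list**
1 | methyl orsellinate (methyl 2,4-dihydroxy-6-methylbenzoate) | COC(=O)c1c(C)cc(O)cc1O | starting material
2 | methyl 3-formyl-2,4-dihydroxy-6-methylbenzoate | COC(=O)c1c(C)cc(O)c(C=O)c1O | intermediate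
3 | methyl 2,4-bis(benzyloxy)-3-formyl-6-methylbenzoate | COC(=O)c1c(C)cc(OCc2ccccc2)c(C=O)c1OCc1ccccc1 | intermediate
4 | ethylene glycol | OCCO | starting material
5 | methyl 2,4-bis(benzyloxy)-3-(1,3-dioxolan-2-yl)-6-methylbenzoate | COC(=O)c1c(C)cc(OCc2ccccc2)c(C2OCCO2)c1OCc1ccccc1 | intermediate
6 | 2,4-bis(benzyloxy)-3-(1,3-dioxolan-2-yl)-6-methylbenzoic acid | OC(=O)c1c(C)cc(OCc2ccccc2)c(C2OCCO2)c1OCc1ccccc1 | intermediate
7 | 2,4-bis(benzyloxy)-3-(1,3-dioxolan-2-yl)-6-methylbenzoyl fluoride | FC(=O)c1c(C)cc(OCc2ccccc2)c(C2OCCO2)c1OCc1ccccc1 | intermediate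
8 | hexane-3,4-dione | CCC(=O)C(=O)CC | starting material
9 | (Z)-4-(trimethylsilyloxy)hex-4-en-3-one | C/C=C(\O[Si](C)(C)C)C(=O)CC | intermediate
10 | (Z)-4-oxohex-2-en-3-yl 2,4-bis(benzyloxy)-3-(1,3-dioxolan-2-yl)-6-methylbenzoate | C/C=C(\OC(=O)c1c(C)cc(OCc2ccccc2)c(C2OCCO2)c1OCc1ccccc1)C(=O)CC | intermediate
11 | dimethyl malonate | COC(=O)CC(=O)OC | starting material
12 | dimethyl 2-(3-{[2,4-bis(benzyloxy)-3-(1,3-dioxolan-2-yl)-6-methylbenzoyl]oxy}-4-oxohexan-2-yl)malonate (present as sodium enolate, diastereomer mixture, not isolated) | COC(=O)C(C(=O)OC)C(C)C(OC(=O)c1c(C)cc(OCc2ccccc2)c(C2OCCO2)c1OCc1ccccc1)C(=O)CC | intermediate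
13 | methyl 5-{[2,4-bis(benzyloxy)-3-(1,3-dioxolan-2-yl)-6-methylbenzoyl]oxy}-3,6-dimethyl-2,4-dioxocyclohexane-1-carboxylate (diastereomer and tautomer mixture) | COC(=O)C1C(C)C(OC(=O)c2c(C)cc(OCc3ccccc3)c(C3OCCO3)c2OCc2ccccc2)C(=O)C(C)C1=O | intermediate
14 | methyl 5-{[2,4-bis(benzyloxy)-3-(1,3-dioxolan-2-yl)-6-methylbenzoyl]oxy}-3-chloro-3,6-dimethyl-2,4-dioxocyclohexane-1-carboxylate (diastereomer mixture, not isolated) | COC(=O)C1C(C)C(OC(=O)c2c(C)cc(OCc3ccccc3)c(C3OCCO3)c2OCc2ccccc2)C(=O)C(C)(Cl)C1=O | intermediate
15 | methyl 5-{[2,4-bis(benzyloxy)-3-(1,3-dioxolan-2-yl)-6-methylbenzoyl]oxy}-2,4-dihydroxy-3,6-dimethylbenzoate | COC(=O)c1c(C)c(OC(=O)c2c(C)cc(OCc3ccccc3)c(C3OCCO3)c2OCc2ccccc2)c(O)c(C)c1O | intermediate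
16 | methyl 5-{[2,4-bis(benzyloxy)-3-formyl-6-methylbenzoyl]oxy}-2,4-dihydroxy-3,6-dimethylbenzoate | COC(=O)c1c(C)c(OC(=O)c2c(C)cc(OCc3ccccc3)c(C=O)c2OCc2ccccc2)c(O)c(C)c1O | intermediate
17 | methyl 5-[(3-formyl-2,4-dihydroxy-6-methylbenzoyl)oxy]-2,4-dihydroxy-3,6-dimethylbenzoate (achiral) | COC(=O)c1c(C)c(OC(=O)c2c(C)cc(O)c(C=O)c2O)c(O)c(C)c1O | target

**Step count**
- Total step count: 11.
- Longest linear sequence: 10 (steps 1–5 and 7–11). Step 6 is a one-step side branch.

**Steps most likely to fail**

1. **Step 8** (Proposed new method).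
   - What may go wrong: the aroyl group may be transferred away from the enol oxygen, the aroate may be displaced in a cyclopropane-forming closure, or the sequence may stall at the open-chain Michael stage.
   - The fallback uses only known depside chemistry. It sets out from 7 and rejoins the route at 17.
   - Ring B is taken ready-made as commercial methyl 2,4-dihydroxy-3,6-dimethylbenzoate (COC(=O)c1c(C)cc(O)c(C)c1O).
   - Rieche formylation at its only free position, C5, gives methyl 5-formyl-2,4-dihydroxy-3,6-dimethylbenzoate F1.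
   - BnBr/K2CO3 gives methyl 2,4-bis(benzyloxy)-5-formyl-3,6-dimethylbenzoate F2.
   - Baeyer–Villiger oxidation with mCPBA gives methyl 2,4-bis(benzyloxy)-5-(formyloxy)-3,6-dimethylbenzoate F3.
   - Methanolysis with catalytic K2CO3 frees methyl 2,4-bis(benzyloxy)-5-hydroxy-3,6-dimethylbenzoate F4, in which O5 is the only free phenol.
   - The sodium phenoxide of F4 (NaH, THF) is acylated with 7 to methyl 2,4-bis(benzyloxy)-5-{[2,4-bis(benzyloxy)-3-(1,3-dioxolan-2-yl)-6-methylbenzoyl]oxy}-3,6-dimethylbenzoate F5.
   - PPTS in aqueous acetone gives methyl 2,4-bis(benzyloxy)-5-{[2,4-bis(benzyloxy)-3-formyl-6-methylbenzoyl]oxy}-3,6-dimethylbenzoate F6.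
   - Hydrogenolysis over Pd/C in EtOAc removes all four benzyl groups and gives 17.

2. **Step 9.**
   - What may go wrong: aromatisation may occur by loss of the aroate instead of by oxidation, positive chlorine may be transferred to ring A, or the α-chloro dione may undergo Favorskii-type contraction.
   - The fallback replaces halogen chemistry by hydride abstraction from a silyl dienol ether. It sets out from 13 and rejoins the route at 16.
   - TMSCl/Et3N in DMF converts both enolisable carbonyl units into methyl 5-{[2,4-bis(benzyloxy)-3-(1,3-dioxolan-2-yl)-6-methylbenzoyl]oxy}-3,6-dimethyl-2,4-bis(trimethylsilyloxy)cyclohexa-1,3-diene-1-carboxylate F7.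
   - DDQ buffered with collidine in CH2Cl2 at 0 °C should abstract the C6 hydride, because the resulting cation is stabilised by both silyloxy groups. Loss of the C5 proton then gives methyl 5-{[2,4-bis(benzyloxy)-3-(1,3-dioxolan-2-yl)-6-methylbenzoyl]oxy}-3,6-dimethyl-2,4-bis(trimethylsilyloxy)benzoate F8.
   - The conditions of step 10 then strip the two silyl ethers and the acetal together and give 16.

3. **Step 7.**
   - What may go wrong: attack on the shielded acyl fluoride may be too slow, so that the released enolate is lost to protodesilylation, aldol self-condensation or C-acylation.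
   - The fallback forms the enol ester from the carboxylate oxygen and an olefination, so the hindered carbonyl is never attacked. It sets out from 6 and rejoins the route at 10.
   - Regitz diazo transfer (p-ABSA, Et3N, MeCN) onto commercial diethyl (2-oxobutyl)phosphonate gives diethyl (1-diazo-2-oxobutyl)phosphonate F9.
   - Rh2(OAc)4-catalysed O–H insertion of its carbenoid into acid 6 gives 1-(diethoxyphosphoryl)-2-oxobutyl 2,4-bis(benzyloxy)-3-(1,3-dioxolan-2-yl)-6-methylbenzoate F10.
   - Horner–Wadsworth–Emmons olefination of F10 with acetaldehyde (LiCl, DBU, MeCN, 0 °C) gives 10. Either alkene geometry serves in step 8.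

**Further compounds**
F1 | step 8 | methyl 5-formyl-2,4-dihydroxy-3,6-dimethylbenzoate | COC(=O)c1c(C)c(C=O)c(O)c(C)c1O
F2 | step 8 | methyl 2,4-bis(benzyloxy)-5-formyl-3,6-dimethylbenzoate | COC(=O)c1c(C)c(C=O)c(OCc2ccccc2)c(C)c1OCc1ccccc1
F3 | step 8 | methyl 2,4-bis(benzyloxy)-5-(formyloxy)-3,6-dimethylbenzoate | COC(=O)c1c(C)c(OC=O)c(OCc2ccccc2)c(C)c1OCc1ccccc1
F4 | step 8 | methyl 2,4-bis(benzyloxy)-5-hydroxy-3,6-dimethylbenzoate | COC(=O)c1c(C)c(O)c(OCc2ccccc2)c(C)c1OCc1ccccc1
F5 | step 8 | methyl 2,4-bis(benzyloxy)-5-{[2,4-bis(benzyloxy)-3-(1,3-dioxolan-2-yl)-6-methylbenzoyl]oxy}-3,6-dimethylbenzoate | COC(=O)c1c(C)c(OC(=O)c2c(C)cc(OCc3ccccc3)c(C3OCCO3)c2OCc2ccccc2)c(OCc2ccccc2)c(C)c1OCc1ccccc1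
F6 | step 8 | methyl 2,4-bis(benzyloxy)-5-{[2,4-bis(benzyloxy)-3-formyl-6-methylbenzoyl]oxy}-3,6-dimethylbenzoate | COC(=O)c1c(C)c(OC(=O)c2c(C)cc(OCc3ccccc3)c(C=O)c2OCc2ccccc2)c(OCc2ccccc2)c(C)c1OCc1ccccc1
F7 | step 9 | methyl 5-{[2,4-bis(benzyloxy)-3-(1,3-dioxolan-2-yl)-6-methylbenzoyl]oxy}-3,6-dimethyl-2,4-bis(trimethylsilyloxy)cyclohexa-1,3-diene-1-carboxylate | COC(=O)C1=C(O[Si](C)(C)C)C(C)=C(O[Si](C)(C)C)C(OC(=O)c2c(C)cc(OCc3ccccc3)c(C3OCCO3)c2OCc2ccccc2)C1C
F8 | step 9 | methyl 5-{[2,4-bis(benzyloxy)-3-(1,3-dioxolan-2-yl)-6-methylbenzoyl]oxy}-3,6-dimethyl-2,4-bis(trimethylsilyloxy)benzoate | COC(=O)c1c(C)c(OC(=O)c2c(C)cc(OCc3ccccc3)c(C3OCCO3)c2OCc2ccccc2)c(O[Si](C)(C)C)c(C)c1O[Si](C)(C)C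
F9 | step 7 | diethyl (1-diazo-2-oxobutyl)phosphonate | CCC(=O)C(=[N+]=[N-])P(=O)(OCC)OCC
F10 | step 7 | 1-(diethoxyphosphoryl)-2-oxobutyl 2,4-bis(benzyloxy)-3-(1,3-dioxolan-2-yl)-6-methylbenzoate | CCC(=O)C(OC(=O)c1c(C)cc(OCc2ccccc2)c(C2OCCO2)c1OCc1ccccc1)P(=O)(OCC)OCC
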